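**Plan**

Numbering (cheilanthane type): ring A is C1–C5/C10, ring B is C5–C10, ring C is C8/C9/C11–C14. The seven-membered ring D is C13–C14–C15–C16–C17–C25–C24, and lactone ring E is C17–C18–C19(=O)–O–C25. C22 and C23 are the methyl groups on C10 and C8.
Cuts: first C24=C25 in ring D, by a vinylogous aldol condensation between the γ-CH2 of a β-substituted butenolide and an aldehyde on C13. Then ring E goes back to a 3-furyl group, followed by cuts at C15–C16 (alkyllithium plus furan-3-carboxamide), C13=C24 (ketone methylenation), C8–C14 (cationic closure of ring C) and C14–C15 (carbomethoxylation), which leads to (+)-manool.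
Forward order: rings A and B come from manool and ring C closes in step 3. Ring E enters as a furan in step 7 and becomes the butenolide in step 11. Ring D closes last, in step 13, which gives the target itself.
Enabling feature: ring E is a γ-alkylidene butenolide whose exocyclic C24=C25 bond is endocyclic in ring D, so C25 is the γ-terminus of a 2-oxyfuran nucleophile and C24 a former aldehyde carbon. C13–H is α to that aldehyde before closure and ε-acidic (through a 5-alkenyl-2-furanolate) after it, so C13 stays mobile and drains into the isomer with C24 equatorial.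
Stereochemistry: C5, C9 and C10 come from manool; C8 and C14 from the chair-like cyclisation and the enolisable C14; C16 from a reagent-controlled ketone reduction. C13 is set by equilibration in the key step, since hydroboration can only deliver the 13-epimer. The E geometry of C24=C25 is fixed by ring D.

Key step: step 13

Remark: α is the face of 5-H, 9-H and 14-H, and β is the face of C22 and C23. Amide 8 is taken as a purchased compound.

Step 1
Reactants: 1 (+)-manool
Product: 2 14,15-dinorlabd-8(17)-en-13-one
Conditions: KMnO4, acetone–H2O, 0 → 23 °C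
Reagents that add atoms: none
Why: Permanganate oxidative cleavage of a vinyl carbinol, in which the open monosubstituted C14=C15 bond is dihydroxylated ahead of the shielded 8(17)-methylene and the resulting 13,14,15-triol is cleaved to the C13 methyl ketone, leaving C5, C9 and C10 untouched.

Step 2
Reactants: 2 14,15-dinorlabd-8(17)-en-13-one
Product: 3 methyl 13-oxo-16-norlabd-8(17)-en-15-oate
Conditions: NaH, (MeO)2CO, THF, reflux; then AcOH
Reagents that add atoms: dimethyl carbonate, COC(=O)OC
Why: Crossed Claisen condensation (carbomethoxylation) under equilibrating conditions acylates the methyl side (C14) rather than C12, because only that product is drained as the unhindered stabilised enolate, and no stereocentre is formed.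

Step 3
Reactants: 3 methyl 13-oxo-16-norlabd-8(17)-en-15-oate
Product: 4 tricyclic β-keto ester (C13 ketone, equatorial 14β-CO2Me, 14α-H, 8β-methyl)
Conditions: SnCl4, moist CH2Cl2, 0 → 23 °C
Reagents that add atoms: none
Why: Cationic olefin cyclisation terminated by a β-keto ester enol, in which protonation of the 8(17)-alkene gives the tertiary C8 cation, the tin-bound enol carbon C14 attacks it from the α face through a chair-like transition state so that C8–C14 is equatorial and C23 axial (β), and the acidic C14 settles with the ester equatorial.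

Step 4
Reactants: 4 tricyclic β-keto ester
Product: 5 exo-methylene ester (C13=C24H2, 14β-CO2Me, 14α-H)
Conditions: Zn, CH2Br2, TiCl4, THF–CH2Cl2, 0 → 23 °C
Reagents that add atoms: dibromomethane, BrCBr
Why: Takai–Lombardo methylenation, whose non-basic gem-dimetallic reagent adds to readily enolised ketones without deprotonating them and leaves esters alone, so C24 is installed with C14 intact.

Step 5
Reactants: 5 exo-methylene ester
Product: 6 homoallylic alcohol (C15–OH)
Conditions: LiAlH4, Et2O, 0 °C
Reagents that add atoms: none
Why: Hydride reduction of the ester to the primary alcohol, with the isolated alkene inert and C14 no longer enolisable afterwards.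

Step 6
Reactants: 6 homoallylic alcohol
Product: 7 C15 iodide
Conditions: I2, PPh3, imidazole, CH2Cl2, 0 → 23 °C
Reagents that add atoms: iodine, [I][I]
Why: Appel-type iodination by SN2 displacement of the alkoxyphosphonium group at the primary carbon C15, with no stereocentre involved.

Step 7
Reactants: 7 C15 iodide; 8 N-methoxy-N-methylfuran-3-carboxamide
Product: 10 furyl ketone (C16 ketone bearing furan-3-yl), via C15 alkyllithium 9 (not isolated)
Conditions: t-BuLi (2.1 equiv), Et2O–pentane, −78 °C; then 8, −78 → 0 °C; aqueous work-up
Reagents that add atoms: none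
Why: Lithium–iodine exchange followed by Weinreb ketone synthesis, in which the 3-butenyl-type alkyllithium does not cyclise and adds only once because the chelated tetrahedral adduct survives until the quench.

Step 8
Reactants: 10 furyl ketone
Product: 11 (16R)-furyl carbinol (16α-OH)
Conditions: (S)-1-methyl-3,3-diphenyltetrahydro-1H,3H-pyrrolo[1,2-c][1,3,2]oxazaborole (0.2 equiv), catecholborane, toluene, −78 °C
Reagents that add atoms: none
Why: Corey–Bakshi–Shibata reduction, in which the (S)-oxazaborolidine binds the ketone anti to the furyl group (the large group, as for aryl alkyl ketones) and delivers hydride to give 16R, while catecholborane at −78 °C leaves the alkene alone.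

Step 9
Reactants: 11 (16R)-furyl carbinol
Product: 12 (16R)-acetate
Conditions: Ac2O, 4-(dimethylamino)pyridine (cat.), pyridine, CH2Cl2, 0 → 23 °C
Reagents that add atoms: acetic anhydride, CC(=O)OC(C)=O
Why: Nucleophile-catalysed O-acylation, which does not touch the C16–O bond and so retains the configuration.

Step 10
Reactants: 12 (16R)-acetate
Product: 14 furan primary alcohol (13α-H, axial 13β-CH2OH), via B-alkyl-9-BBN adduct 13 (not isolated)
Conditions: 9-borabicyclo[3.3.1]nonane, THF, 23 → 45 °C; then NaBO3·4H2O, H2O, 23 °C
Reagents that add atoms: sodium perborate tetrahydrate, [Na+].[Na+].O[B-]1(O)OO[B-](O)(O)OO1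
Why: Anti-Markovnikov hydroboration–oxidation, in which the borane reaches C13=C24 only from the α face because the axial C23 methyl blocks the β face, so hydrogen is placed 13α and the CH2OH arm is axial, an outcome that is tolerated because C13 is reset in step 13.

Step 11
Reactants: 14 furan primary alcohol
Product: 16 butenolide alcohol (ring E as 4-substituted furan-2(5H)-one), via 25-hydroxybutenolide 15 (not isolated)
Conditions: O2, hν, tetraphenylporphyrin (cat.), iPr2NEt, CH2Cl2, −78 °C; then MeOH, NaBH4, −20 → 0 °C; then 1 M HCl
Reagents that add atoms: dioxygen, O=O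
Why: Singlet-oxygen [4+2] cycloaddition to the furan and Kornblum–DeLaMare fragmentation of the endoperoxide by removal of the less hindered C19–H give 15 regioselectively, and borohydride reduction of its ring-opened aldehyde form with acid relactonisation gives the β-substituted butenolide with C25 as CH2.

Step 12
Reactants: 16 butenolide alcohol
Product: 17 axial aldehyde (13α-H, 13β-CHO)
Conditions: Dess–Martin periodinane, CH2Cl2, 0 → 23 °C
Reagents that add atoms: none
Why: Dess–Martin oxidation stops at the aldehyde under near-neutral conditions and leaves the acetate and the butenolide untouched.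

Step 13
Reactants: 17 axial aldehyde
Product: 21 CNP0193439.1, via equatorial aldehyde 18 (not isolated), via silyloxyfuran aldehyde 19 (not isolated), via aldol silyl ether 20 (not isolated)
Conditions: DBU (0.2 equiv), CH2Cl2, 23 °C; then iPr2NEt, TBSOTf, −78 → 0 °C; then DBU (5 equiv), 0 → 40 °C
Reagents that add atoms: none
Why: Catalytic DBU first equilibrates the aldehyde α-centre (17 to 18 through the enolate), TBSOTf/iPr2NEt then turns ring E into the 2-silyloxyfuran 19, whose γ-carbon C25 adds to the silyl-activated aldehyde carbon C24 (intramolecular vinylogous Mukaiyama aldol) to give 20, and excess DBU removes the acidic C25–H and expels silanolate (E1cB) to form C24=C25. The closest known reaction type is the one-pot silylative vinylogous aldol/β-elimination of β-substituted butenolides with aldehydes to γ-ylidenebutenolides, run here within one molecule. Ring D closes in a 7-(enolendo)-exo-trig mode, helped by the gauche vicinal arms on C13 and C14 of the rigid ring C. The C24 and C25 centres of 20 are erased by the elimination, the alkene can only be E (C13 cis to C17, the isomer an open-chain condensation would disfavour) because it is endocyclic in ring D, and C13 is under thermodynamic control both before closure (α to CHO) and after it (deprotonation gives an aromatic 5-alkenyl-2-furanolate), with only the 13β-H isomer escaping the syn-diaxial contact of C24 with the C23 methyl on C8, so all isomers funnel into 21. The step needs attack through C25 rather than C18, both of which would give a seven-membered ring, and this is secured by the γ-selectivity of silyloxyfurans and by the fact that only the γ-adduct carries the acidic proton for the irreversible elimination. The C16 acetate is kept because no resonance form of the silyloxyfuran or furanolate places charge on C17, so acetate is never a β-leaving group.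

**Compound list**

1 | (+)-manool, (13R)-labda-8(17),14-dien-13-ol | C=C[C@](C)(O)CC[C@H]1C(=C)CC[C@H]2C(C)(C)CCC[C@]12C | starting material
2 | 14,15-dinorlabd-8(17)-en-13-one | CC(=O)CC[C@H]1C(=C)CC[C@H]2C(C)(C)CCC[C@]12C | intermediate
3 | methyl 13-oxo-16-norlabd-8(17)-en-15-oate | COC(=O)CC(=O)CC[C@H]1C(=C)CC[C@H]2C(C)(C)CCC[C@]12C | intermediate
4 | tricyclic β-keto ester (13-oxo, 14β-CO2Me, 5α-H, 9α-H, 14α-H, 8β- and 10β-methyl) | COC(=O)[C@@H]2C(=O)CC[C@H]1[C@@]2(C)CC[C@H]2C(C)(C)CCC[C@]12C | intermediate
5 | exo-methylene ester (C13=C24H2, 14β-CO2Me) | COC(=O)[C@@H]2C(=C)CC[C@H]1[C@@]2(C)CC[C@H]2C(C)(C)CCC[C@]12C | intermediate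
6 | homoallylic alcohol (C15–OH) | OC[C@@H]2C(=C)CC[C@H]1[C@@]2(C)CC[C@H]2C(C)(C)CCC[C@]12C | intermediate
7 | C15 iodide | IC[C@@H]2C(=C)CC[C@H]1[C@@]2(C)CC[C@H]2C(C)(C)CCC[C@]12C | intermediate
8 | N-methoxy-N-methylfuran-3-carboxamide | CON(C)C(=O)c1ccoc1 | starting material
9 | C15 alkyllithium | [Li]C[C@@H]2C(=C)CC[C@H]1[C@@]2(C)CC[C@H]2C(C)(C)CCC[C@]12C | intermediate
10 | furyl ketone (C16=O, furan-3-yl on C16) | O=C(c1ccoc1)C[C@@H]2C(=C)CC[C@H]1[C@@]2(C)CC[C@H]2C(C)(C)CCC[C@]12C | intermediate
11 | (16R)-furyl carbinol | O[C@@H](c1ccoc1)C[C@@H]2C(=C)CC[C@H]1[C@@]2(C)CC[C@H]2C(C)(C)CCC[C@]12C | intermediate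
12 | (16R)-acetate | CC(=O)O[C@@H](c1ccoc1)C[C@@H]2C(=C)CC[C@H]1[C@@]2(C)CC[C@H]2C(C)(C)CCC[C@]12C | intermediate
13 | B-alkyl-9-BBN adduct (boron on C24, 13α-H) | CC(=O)O[C@@H](c1ccoc1)C[C@@H]2[C@H](CB3C4CCCC3CCC4)CC[C@H]1[C@@]2(C)CC[C@H]2C(C)(C)CCC[C@]12C | intermediate
14 | furan primary alcohol (13α-H, axial 13β-CH2OH) | CC(=O)O[C@@H](c1ccoc1)C[C@@H]2[C@H](CO)CC[C@H]1[C@@]2(C)CC[C@H]2C(C)(C)CCC[C@]12C | intermediate
15 | 25-hydroxybutenolide (both C25 epimers) | CC(=O)O[C@@H](C1=CC(=O)OC1O)C[C@@H]2[C@H](CO)CC[C@H]1[C@@]2(C)CC[C@H]2C(C)(C)CCC[C@]12C | intermediate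
16 | butenolide alcohol | CC(=O)O[C@@H](C1=CC(=O)OC1)C[C@@H]2[C@H](CO)CC[C@H]1[C@@]2(C)CC[C@H]2C(C)(C)CCC[C@]12C | intermediate
17 | axial aldehyde (13α-H) | CC(=O)O[C@@H](C1=CC(=O)OC1)C[C@@H]2[C@H](C=O)CC[C@H]1[C@@]2(C)CC[C@H]2C(C)(C)CCC[C@]12C | intermediate
18 | equatorial aldehyde (13β-H) | CC(=O)O[C@@H](C1=CC(=O)OC1)C[C@@H]2[C@@H](C=O)CC[C@H]1[C@@]2(C)CC[C@H]2C(C)(C)CCC[C@]12C | intermediate
19 | silyloxyfuran aldehyde (2-TBSO-furan, substituted at its C4) | CC(=O)O[C@@H](c1coc(O[Si](C)(C)C(C)(C)C)c1)C[C@@H]2[C@@H](C=O)CC[C@H]1[C@@]2(C)CC[C@H]2C(C)(C)CCC[C@]12C | intermediate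
20 | aldol silyl ether (ring D closed, mixture at C24 and C25) | CC(=O)O[C@@H]1C[C@@H]2[C@@H](C(O[Si](C)(C)C(C)(C)C)C3OC(=O)C=C31)CC[C@H]1[C@@]2(C)CC[C@H]2C(C)(C)CCC[C@]12C | intermediate
21 | CNP0193439.1 (16α-acetoxy, 13β-H, 14α-H, E-C24=C25) | CC(=O)O[C@@H]1C[C@@H]2[C@@H](C=C3OC(=O)C=C31)CC[C@H]1[C@@]2(C)CC[C@H]2C(C)(C)CCC[C@]12C | target

Total step count: 13. Longest linear sequence: 13 steps (1 to 21).

**Steps most likely to fail**

Risk 1, step 13. The α-branched aldehyde may undergo enol silylation instead of activation. The seven-membered closure may be slow enough for intermolecular aldol addition to compete. Attack may occur through C18, or C13 may not equilibrate fully. The fallback closes ring D with the furan as nucleophile and oxidises ring E afterwards. It sets out from 14. Dess–Martin oxidation gives the axial furan aldehyde F1, and DBU equilibrates it to the equatorial furan aldehyde F2. BF3·OEt2 with Et3SiH in CH2Cl2 at −78 °C lets furan carbon C25 attack the activated aldehyde (Friedel–Crafts hydroxyalkylation) and reduces the furfuryl cation in the same flask to the furan-fused pentacycle F3. Singlet oxygen with iPr2NEt converts this into the 25-hydroxybutenolide pentacycle F4, and MsCl/Et3N dehydrates it towards C24. The fallback comes back to the route at 21.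

Risk 2, step 4. The titanium–zinc reagent may chelate or protonolyse on the enolisable β-keto ester so that carbonyl addition stalls, or the new double bond may migrate into conjugation with the ester. The fallback installs C24 by cross-coupling instead of carbonyl olefination. It sets out from 4. NaH/PhNTf2 gives the enol triflate F5, and Kumada coupling with Me3SiCH2MgCl under Pd(PPh3)4 catalysis gives the allylsilane ester F6. Bu4NF/AcOH then removes silicon, and the dienolate is protonated at C14 from the open α face (axial protonation, 14α-H), which moves the double bond to C13=C24. The fallback comes back to the route at 5.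

Risk 3, step 8. Facial selectivity may be poor if the branched C15 arm competes with the furyl group as the larger substituent, or if the chiral substrate is mismatched with the catalyst. The fallback makes both epimers useful instead of relying on reagent control. It sets out from 10. NaBH4 in MeOH gives 11 together with the (16S)-furyl carbinol F7. After separation, F7 is esterified with inversion (Mitsunobu reaction: AcOH, PPh3, DIAD) while 11 is acetylated as in step 9. Both streams come back to the route at 12.

**Further compounds**

F1 | step 13 | axial furan aldehyde | CC(=O)O[C@@H](c1ccoc1)C[C@@H]2[C@H](C=O)CC[C@H]1[C@@]2(C)CC[C@H]2C(C)(C)CCC[C@]12C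
F2 | step 13 | equatorial furan aldehyde | CC(=O)O[C@@H](c1ccoc1)C[C@@H]2[C@@H](C=O)CC[C@H]1[C@@]2(C)CC[C@H]2C(C)(C)CCC[C@]12C
F3 | step 13 | furan-fused pentacycle | CC(=O)O[C@@H]1C[C@@H]2[C@@H](Cc3occc31)CC[C@H]1[C@@]2(C)CC[C@H]2C(C)(C)CCC[C@]12C
F4 | step 13 | 25-hydroxybutenolide pentacycle | CC(=O)O[C@@H]1C[C@@H]2[C@@H](CC3(O)OC(=O)C=C31)CC[C@H]1[C@@]2(C)CC[C@H]2C(C)(C)CCC[C@]12C
F5 | step 4 | enol triflate | COC(=O)C2=C(OS(=O)(=O)C(F)(F)F)CC[C@H]1[C@@]2(C)CC[C@H]2C(C)(C)CCC[C@]12C
F6 | step 4 | allylsilane ester | COC(=O)C2=C(C[Si](C)(C)C)CC[C@H]1[C@@]2(C)CC[C@H]2C(C)(C)CCC[C@]12C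
F7 | step 8 | (16S)-furyl carbinol | O[C@H](c1ccoc1)C[C@@H]2C(=C)CC[C@H]1[C@@]2(C)CC[C@H]2C(C)(C)CCC[C@]12C
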